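Numbering: O1, C2, C3, C3a–C7a is the dihydrobenzofuran carrying the guaiacyl group (C2) and the 3,5-dihydroxyphenyl group (C3). O1', C2', C3', C3a'–C7a' is the one carrying the 4-hydroxyphenyl group (C2') and the styryl group (C6'), and C3' is bonded to C6.
Enabling feature: C3' is a diarylmethine on benzo carbon C3a', which stands between the oxygen-bearing carbons C4' and C7a', and its ring neighbour C2' is a benzylic ether carbon. A carbene centred on C3' therefore has the O–CH2Ar hydrogens of either flanking ether in a 1,5-relationship, and C3/C3a/C4/C7a/C2 repeat this pattern.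
Retrosynthetic cuts, in order: the O–Si bonds and the two spare O–CH2Ar bonds; the stilbene C=C; C2–C3; C3–C3a; C2'–C3'; C3'–C3a'.
Forward: an aryllithium/nitrile union makes C3a'–C3' as a hydrazone, and carbene C–H insertion closes the primed dihydrofuran. A second such union at a bromine kept on the future C3a makes C3a–C3, and a second insertion closes the unprimed dihydrofuran. The C6' amide then becomes aldehyde and E-stilbene, and fluoride unmasks all phenols.
Stereochemistry: C3' comes from Rh2(R-PTAD)4 and C3 from Rh2(S-PTAD)4, two independent catalyst-controlled events. C2' and C2 follow by acid equilibration to the trans rings, and the alkene geometry comes from the Horner–Wadsworth–Emmons reaction.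

Key step: step 13

Assumption: Rh2(R-PTAD)4 is taken to give the 3'R centre. If the sense of induction on this substrate class is the opposite, the catalysts of steps 13 and 17 change places and nothing else changes.
Abbreviations: TIPS = triisopropylsilyl; PTAD = (1-adamantyl)(N-phthalimido)acetate; DIC = N,N'-diisopropylcarbodiimide; HOBt = 1-hydroxybenzotriazole; DIAD = diisopropyl azodicarboxylate.

Step 1
Reactants: 1 4-hydroxybenzaldehyde
Product: 2 4-(triisopropylsilyloxy)benzaldehyde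
Conditions: TIPSCl, imidazole, DMF, rt
Reagents that add atoms: chlorotriisopropylsilane, CC(C)[Si](Cl)(C(C)C)C(C)C
Why: Imidazole-promoted O-silylation of a phenol, with the bulky TIPS group chosen because it must later survive aryllithiums, hydrazine, dilute acid and Mitsunobu conditions.

Step 2
Reactants: 2 4-(triisopropylsilyloxy)benzaldehyde
Product: 3 [4-(triisopropylsilyloxy)phenyl]methanol
Conditions: NaBH4, MeOH, 0 °C
Reagents that add atoms: none
Why: Borohydride reduction of an aromatic aldehyde, to which aryl silyl ethers are inert.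

Step 3
Reactants: 3 [4-(triisopropylsilyloxy)phenyl]methanol
Product: 4 diethyl [4-(triisopropylsilyloxy)benzyl]phosphonate
Conditions: P(OEt)3, ZnI2, toluene, reflux
Reagents that add atoms: triethyl phosphite, CCOP(OCC)OCC
Why: ZnI2-promoted Michaelis–Arbuzov-type conversion of an electron-rich benzylic alcohol into its phosphonate by phosphite exchange and rearrangement, which avoids a labile 4-silyloxybenzyl halide.

Step 4
Reactants: 5 vanillin (4-hydroxy-3-methoxybenzaldehyde)
Product: 6 3-methoxy-4-(triisopropylsilyloxy)benzaldehyde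
Conditions: TIPSCl, imidazole, DMF, rt
Reagents that add atoms: chlorotriisopropylsilane, CC(C)[Si](Cl)(C(C)C)C(C)C
Why: The same phenol O-silylation as in step 1, which is routine for vanillin.

Step 5
Reactants: 6 3-methoxy-4-(triisopropylsilyloxy)benzaldehyde
Product: 7 [3-methoxy-4-(triisopropylsilyloxy)phenyl]methanol
Conditions: NaBH4, MeOH, 0 °C
Reagents that add atoms: none
Why: Borohydride reduction of an aromatic aldehyde, as in step 2.

Step 6
Reactants: 8 4-bromo-3,5-dihydroxybenzoic acid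
Product: 9 4-bromo-N,N-diethyl-3,5-dihydroxybenzamide
Conditions: Et2NH (excess), DIC, HOBt, DMF, 0 °C to rt
Reagents that add atoms: diethylamine, CCNCC
Why: Carbodiimide/HOBt amide coupling in which excess amine cleaves any transient phenolic ester, and the diethylamide is the carboxyl spectator because it resists hydrazine and cold aryllithiums (an ester would not) yet goes to the aldehyde in one step.

Step 7
Reactants: 9 4-bromo-N,N-diethyl-3,5-dihydroxybenzamide; 3 [4-(triisopropylsilyloxy)phenyl]methanol (2.4 equiv)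
Product: 10 4-bromo-N,N-diethyl-3,5-bis[4-(triisopropylsilyloxy)benzyloxy]benzamide
Conditions: PPh3, DIAD, THF, 0 °C to rt
Reagents that add atoms: none
Why: Double Mitsunobu etherification of the acidic bromoresorcinol hydroxyls with a primary benzylic alcohol, under neutral conditions that cannot desilylate.

Step 8
Reactants: 8 4-bromo-3,5-dihydroxybenzoic acid
Product: 11 4-bromo-3,5-dihydroxybenzamide
Conditions: DIC, HOBt, DMF, 0 °C; then NH3 (7 M in MeOH), rt
Reagents that add atoms: ammonia, N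
Why: The same carbodiimide/HOBt activation, with the active ester intercepted by ammonia.

Step 9
Reactants: 11 4-bromo-3,5-dihydroxybenzamide
Product: 12 3,5-bis(allyloxy)-4-bromobenzamide
Conditions: allyl bromide, K2CO3, acetone, reflux
Reagents that add atoms: allyl bromide, C=CCBr
Why: Williamson etherification in which the phenoxides react far faster than the primary carboxamide, with allyl chosen because it is inert to the acid phase of step 13, where further electron-rich benzylic ethers on this ring would be a liability.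

Step 10
Reactants: 12 3,5-bis(allyloxy)-4-bromobenzamide
Product: 13 3,5-bis(allyloxy)-4-bromobenzonitrile
Conditions: (CF3CO)2O, pyridine, CH2Cl2, 0 °C
Reagents that add atoms: none
Why: Standard dehydration of a primary amide to the nitrile with trifluoroacetic anhydride/pyridine, which leaves allyl ethers and the aryl bromide untouched.

Step 11
Reactants: 14 3,5-dihydroxybenzonitrile
Product: 15 3,5-bis(triisopropylsilyloxy)benzonitrile
Conditions: TIPSCl, imidazole, DMF, rt
Reagents that add atoms: chlorotriisopropylsilane, CC(C)[Si](Cl)(C(C)C)C(C)C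
Why: Double phenol O-silylation, as in step 1.

Step 12
Reactants: 10 4-bromo-N,N-diethyl-3,5-bis[4-(triisopropylsilyloxy)benzyloxy]benzamide; 13 3,5-bis(allyloxy)-4-bromobenzonitrile
Product: 18 hydrazone of [3,5-bis(allyloxy)-4-bromophenyl] {4-(diethylcarbamoyl)-2,6-bis[4-(triisopropylsilyloxy)benzyloxy]phenyl} ketone, via aryllithium 16 (not isolated), via ketimine 17 (not isolated)
Conditions: 10, n-BuLi, THF, −78 °C; 13, −78 to −20 °C; AcOH; N2H4 (1 M in THF), EtOH, rt to 40 °C
Reagents that add atoms: hydrazine, NN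
Why: Bromine–lithium exchange outruns attack on the diethylamide at −78 °C, the aryllithium adds once to the nitrile faster than it exchanges with the second aryl bromide (organolithium–nitrile addition), and the protonated N–H ketimine transiminates with hydrazine far more readily than a doubly ortho-substituted benzophenone would condense.

Step 13
Reactants: 18 hydrazone of [3,5-bis(allyloxy)-4-bromophenyl] {4-(diethylcarbamoyl)-2,6-bis[4-(triisopropylsilyloxy)benzyloxy]phenyl} ketone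
Product: 21 (2R,3R)-3-[3,5-bis(allyloxy)-4-bromophenyl]-N,N-diethyl-2-[4-(triisopropylsilyloxy)phenyl]-4-[4-(triisopropylsilyloxy)benzyloxy]-2,3-dihydrobenzofuran-6-carboxamide (trans; 2'R,3'R in target numbering), via diazo compound 19 (not isolated), via cis adduct 20 (not isolated)
Conditions: MnO2, CH2Cl2, rt, filtered through Celite under Ar; Rh2(R-PTAD)4 (1 mol %), 0 °C; then CF3CO2H (small excess over the amide), same flask, −20 to 0 °C
Reagents that add atoms: none
Why: MnO2 dehydrogenates the hydrazone to diaryldiazomethane 19, which loses N2 at the dirhodium tetracarboxylate to give a donor–donor carbene whose low electrophilicity should leave the allyl C=C bonds, the aryl bromide and the amide alone. The carbene carbon (C3') takes a hydrogen, in hydride-like fashion, from an O–CH2Ar group made electron-rich by its 4-silyloxy substituent, and the two carbons collapse to the C2'–C3' bond; this is the known enantioselective intramolecular C–H insertion of diaryl carbenes generated from hydrazones, and it closes the ring C3'–C3a'–C7a'–O1'–C2' by 1,5-insertion. C3' is fixed by the chiral carboxylate pocket of the catalyst, which distinguishes the two faces of the carbene, and the compact insertion transition state places the two aryl groups cis, giving 20 (2'S,3'R). CF3CO2H then protonates O1', the C2'–O1' bond ionises reversibly to a 4-silyloxybenzyl cation held next to its own phenol, and reclosure should funnel the material to the less strained trans isomer 21 (2'R,3'R), while C3', which bears no leaving group, is untouched. Site selectivity needs no control, because the two ortho ethers are interchanged by rotation about the C3a'–C3' bond and give the same product, and every other C–H bond (allyl ethers meta to the carbene, amide ethyl groups para) is out of reach. The acid phase relies on the secondary, strain-assisted and intramolecularly reversible ionisation at C2' being much faster than loss of the primary benzyl ether on O–C4', hence little acid, no external nucleophile and low temperature.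

Step 14
Reactants: 21 trans dihydrobenzofuran bis(allyl ether)
Product: 22 (2R,3R)-3-(4-bromo-3,5-dihydroxyphenyl)-N,N-diethyl-2-[4-(triisopropylsilyloxy)phenyl]-4-[4-(triisopropylsilyloxy)benzyloxy]-2,3-dihydrobenzofuran-6-carboxamide
Conditions: Pd(PPh3)4 (5 mol %), morpholine, THF, rt
Reagents that add atoms: none
Why: Tsuji–Trost-type deallylation, in which zerovalent palladium ionises the aryl allyl ethers to π-allyl complexes that morpholine captures, at a temperature where the hindered, electron-rich C–Br bond should not undergo oxidative addition.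

Step 15
Reactants: 22 bromoresorcinol; 7 [3-methoxy-4-(triisopropylsilyloxy)phenyl]methanol (2.4 equiv)
Product: 23 (2R,3R)-3-{4-bromo-3,5-bis[3-methoxy-4-(triisopropylsilyloxy)benzyloxy]phenyl}-N,N-diethyl-2-[4-(triisopropylsilyloxy)phenyl]-4-[4-(triisopropylsilyloxy)benzyloxy]-2,3-dihydrobenzofuran-6-carboxamide
Conditions: PPh3, DIAD, THF, 0 °C to rt
Reagents that add atoms: none
Why: Double Mitsunobu etherification as in step 7, placing on both oxygens beside the bromine the guaiacylmethyl groups that supply C2 in the second ring closure.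

Step 16
Reactants: 23 bromide with two guaiacylmethyl ethers; 15 3,5-bis(triisopropylsilyloxy)benzonitrile
Product: 26 hydrazone in which the bromine of 23 is replaced by C(=NNH2)[3,5-bis(triisopropylsilyloxy)phenyl], via aryllithium 24 (not isolated), via ketimine 25 (not isolated)
Conditions: 23, n-BuLi, THF, −78 °C; 15 (excess), −78 to −20 °C; AcOH; N2H4 (1 M in THF), EtOH, rt to 40 °C
Reagents that add atoms: hydrazine, NN
Why: The sequence of step 12 (bromine–lithium exchange, organolithium–nitrile addition, transimination with hydrazine) is repeated, with the exchange far faster at −78 °C than removal of C3'–H or of an O–CH2Ar hydrogen, so the existing stereocentres should be kept.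

Step 17
Reactants: 26 second hydrazone
Product: 29 (2S,3S,2'R,3'R)-bis(dihydrobenzofuran) amide: C2 3-methoxy-4-(TIPSO)phenyl; C3 3,5-bis(TIPSO)phenyl; O–C4 3-methoxy-4-(TIPSO)benzyl; C2' 4-(TIPSO)phenyl; O–C4' 4-(TIPSO)benzyl; C6' CONEt2, via diazo compound 27 (not isolated), via cis adduct 28 (not isolated)
Conditions: MnO2, CH2Cl2, rt, filtered through Celite under Ar; Rh2(S-PTAD)4 (1 mol %), 0 °C; then CF3CO2H, same flask, −20 to 0 °C
Reagents that add atoms: none
Why: The donor–donor carbene 1,5-C–H insertion of step 13 is repeated with the enantiomeric catalyst, which should fix C3 as S regardless of the distant C2'/C3' centres (the two guaiacylmethyl ethers are interchanged by rotation of the central ring, so either gives the same product), and the acid phase then equilibrates C2 to the trans (2S,3S) ring by reversible C2–O1 ionisation, while the already trans primed ring can only return to itself.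

Step 18
Reactants: 29 bis(dihydrobenzofuran) amide
Product: 30 the corresponding C6' carbaldehyde (CONEt2 of 29 replaced by CHO; 2S,3S,2'R,3'R)
Conditions: Cp2Zr(H)Cl (2 equiv), THF, rt; then H2O, silica gel
Reagents that add atoms: water, O
Why: Chemoselective reduction of a tertiary benzamide with Cp2Zr(H)Cl, in which one hydride transfer gives a zirconium-bound hemiaminal that is not reduced further and releases the aldehyde on hydrolysis, with silyl and benzyl ethers inert.

Step 19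
Reactants: 30 aldehyde; 4 diethyl [4-(triisopropylsilyloxy)benzyl]phosphonate
Product: 31 fully protected gnetin K: CHO of 30 replaced by (E)-CH=CH[4-(TIPSO)phenyl]
Conditions: 4, KN(SiMe3)2, THF, −78 to 0 °C; then 30, 0 °C to rt
Reagents that add atoms: none
Why: Horner–Wadsworth–Emmons olefination of an aromatic aldehyde with a benzylic phosphonate anion, which reliably gives the E-stilbene and uses a base too weak and too hindered to touch C3–H, C3'–H or the silyl ethers.

Step 20
Reactants: 31 fully protected gnetin K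
Product: 33 gnetin K, via heptaphenol 32 (not isolated)
Conditions: Bu4NF (10 equiv), n-C12H25SH (10 equiv), THF, 0 °C to rt, Ar; then AcOH
Reagents that add atoms: none
Why: Fluoride removes the seven silyl groups, the two 4-oxidobenzyl aryl ethers then fragment by 1,6-elimination (the self-immolative cleavage used in fluoride-triggered phenol release), the thiol traps both quinone methides by 1,6-addition, and all four stereocentres already sit in the thermodynamically preferred trans rings.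

Compound list
1 | 4-hydroxybenzaldehyde | O=Cc1ccc(O)cc1 | starting material
2 | 4-(triisopropylsilyloxy)benzaldehyde | O=Cc1ccc(O[Si](C(C)C)(C(C)C)C(C)C)cc1 | intermediate
3 | [4-(triisopropylsilyloxy)phenyl]methanol | OCc1ccc(O[Si](C(C)C)(C(C)C)C(C)C)cc1 | intermediate
4 | diethyl [4-(triisopropylsilyloxy)benzyl]phosphonate | CCOP(=O)(OCC)Cc1ccc(O[Si](C(C)C)(C(C)C)C(C)C)cc1 | intermediate
5 | vanillin | COc1cc(C=O)ccc1O | starting material
6 | 3-methoxy-4-(triisopropylsilyloxy)benzaldehyde | COc1cc(C=O)ccc1O[Si](C(C)C)(C(C)C)C(C)C | intermediate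
7 | [3-methoxy-4-(triisopropylsilyloxy)phenyl]methanol | COc1cc(CO)ccc1O[Si](C(C)C)(C(C)C)C(C)C | intermediate
8 | 4-bromo-3,5-dihydroxybenzoic acid | OC(=O)c1cc(O)c(Br)c(O)c1 | starting material
9 | 4-bromo-N,N-diethyl-3,5-dihydroxybenzamide | CCN(CC)C(=O)c1cc(O)c(Br)c(O)c1 | intermediate
10 | 4-bromo-N,N-diethyl-3,5-bis[4-(triisopropylsilyloxy)benzyloxy]benzamide | CCN(CC)C(=O)c1cc(OCc2ccc(O[Si](C(C)C)(C(C)C)C(C)C)cc2)c(Br)c(OCc2ccc(O[Si](C(C)C)(C(C)C)C(C)C)cc2)c1 | intermediate
11 | 4-bromo-3,5-dihydroxybenzamide | NC(=O)c1cc(O)c(Br)c(O)c1 | intermediate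
12 | 3,5-bis(allyloxy)-4-bromobenzamide | NC(=O)c1cc(OCC=C)c(Br)c(OCC=C)c1 | intermediate
13 | 3,5-bis(allyloxy)-4-bromobenzonitrile | N#Cc1cc(OCC=C)c(Br)c(OCC=C)c1 | intermediate
14 | 3,5-dihydroxybenzonitrile | N#Cc1cc(O)cc(O)c1 | starting material
15 | 3,5-bis(triisopropylsilyloxy)benzonitrile | N#Cc1cc(O[Si](C(C)C)(C(C)C)C(C)C)cc(O[Si](C(C)C)(C(C)C)C(C)C)c1 | intermediate
16 | aryllithium from 10 (Li in place of Br) | CCN(CC)C(=O)c1cc(OCc2ccc(O[Si](C(C)C)(C(C)C)C(C)C)cc2)c([Li])c(OCc2ccc(O[Si](C(C)C)(C(C)C)C(C)C)cc2)c1 | intermediate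
17 | N–H ketimine of the diaryl ketone of 18 | N=C(c1cc(OCC=C)c(Br)c(OCC=C)c1)c1c(OCc2ccc(O[Si](C(C)C)(C(C)C)C(C)C)cc2)cc(cc1OCc1ccc(O[Si](C(C)C)(C(C)C)C(C)C)cc1)C(=O)N(CC)CC | intermediate
18 | hydrazone of [3,5-bis(allyloxy)-4-bromophenyl] {4-(diethylcarbamoyl)-2,6-bis[4-(triisopropylsilyloxy)benzyloxy]phenyl} ketone | NN=C(c1cc(OCC=C)c(Br)c(OCC=C)c1)c1c(OCc2ccc(O[Si](C(C)C)(C(C)C)C(C)C)cc2)cc(cc1OCc1ccc(O[Si](C(C)C)(C(C)C)C(C)C)cc1)C(=O)N(CC)CC | intermediate
19 | diaryldiazomethane from 18 | [N-]=[N+]=C(c1cc(OCC=C)c(Br)c(OCC=C)c1)c1c(OCc2ccc(O[Si](C(C)C)(C(C)C)C(C)C)cc2)cc(cc1OCc1ccc(O[Si](C(C)C)(C(C)C)C(C)C)cc1)C(=O)N(CC)CC | intermediate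
20 | (2S,3R)-cis isomer of 21 | C=CCOc1cc(cc(OCC=C)c1Br)[C@@H]1c2c(OCc3ccc(O[Si](C(C)C)(C(C)C)C(C)C)cc3)cc(cc2O[C@@H]1c1ccc(O[Si](C(C)C)(C(C)C)C(C)C)cc1)C(=O)N(CC)CC | intermediate
21 | (2R,3R)-3-[3,5-bis(allyloxy)-4-bromophenyl]-N,N-diethyl-2-[4-(triisopropylsilyloxy)phenyl]-4-[4-(triisopropylsilyloxy)benzyloxy]-2,3-dihydrobenzofuran-6-carboxamide | C=CCOc1cc(cc(OCC=C)c1Br)[C@@H]1c2c(OCc3ccc(O[Si](C(C)C)(C(C)C)C(C)C)cc3)cc(cc2O[C@H]1c1ccc(O[Si](C(C)C)(C(C)C)C(C)C)cc1)C(=O)N(CC)CC | intermediate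
22 | (2R,3R)-3-(4-bromo-3,5-dihydroxyphenyl) analogue of 21 | Oc1cc(cc(O)c1Br)[C@@H]1c2c(OCc3ccc(O[Si](C(C)C)(C(C)C)C(C)C)cc3)cc(cc2O[C@H]1c1ccc(O[Si](C(C)C)(C(C)C)C(C)C)cc1)C(=O)N(CC)CC | intermediate
23 | (2R,3R)-3-{4-bromo-3,5-bis[3-methoxy-4-(triisopropylsilyloxy)benzyloxy]phenyl} analogue of 21 | Brc1c(OCc2ccc(O[Si](C(C)C)(C(C)C)C(C)C)c(OC)c2)cc(cc1OCc1ccc(O[Si](C(C)C)(C(C)C)C(C)C)c(OC)c1)[C@@H]1c2c(OCc3ccc(O[Si](C(C)C)(C(C)C)C(C)C)cc3)cc(cc2O[C@H]1c1ccc(O[Si](C(C)C)(C(C)C)C(C)C)cc1)C(=O)N(CC)CC | intermediate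
24 | aryllithium from 23 (Li in place of Br) | [Li]c1c(OCc2ccc(O[Si](C(C)C)(C(C)C)C(C)C)c(OC)c2)cc(cc1OCc1ccc(O[Si](C(C)C)(C(C)C)C(C)C)c(OC)c1)[C@@H]1c2c(OCc3ccc(O[Si](C(C)C)(C(C)C)C(C)C)cc3)cc(cc2O[C@H]1c1ccc(O[Si](C(C)C)(C(C)C)C(C)C)cc1)C(=O)N(CC)CC | intermediate
25 | N–H ketimine: Br of 23 replaced by C(=NH)[3,5-bis(TIPSO)phenyl] | N=C(c1cc(O[Si](C(C)C)(C(C)C)C(C)C)cc(O[Si](C(C)C)(C(C)C)C(C)C)c1)c1c(OCc2ccc(O[Si](C(C)C)(C(C)C)C(C)C)c(OC)c2)cc(cc1OCc1ccc(O[Si](C(C)C)(C(C)C)C(C)C)c(OC)c1)[C@@H]1c2c(OCc3ccc(O[Si](C(C)C)(C(C)C)C(C)C)cc3)cc(cc2O[C@H]1c1ccc(O[Si](C(C)C)(C(C)C)C(C)C)cc1)C(=O)N(CC)CC | intermediate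
26 | hydrazone: Br of 23 replaced by C(=NNH2)[3,5-bis(TIPSO)phenyl] | NN=C(c1cc(O[Si](C(C)C)(C(C)C)C(C)C)cc(O[Si](C(C)C)(C(C)C)C(C)C)c1)c1c(OCc2ccc(O[Si](C(C)C)(C(C)C)C(C)C)c(OC)c2)cc(cc1OCc1ccc(O[Si](C(C)C)(C(C)C)C(C)C)c(OC)c1)[C@@H]1c2c(OCc3ccc(O[Si](C(C)C)(C(C)C)C(C)C)cc3)cc(cc2O[C@H]1c1ccc(O[Si](C(C)C)(C(C)C)C(C)C)cc1)C(=O)N(CC)CC | intermediate
27 | diaryldiazomethane from 26 | [N-]=[N+]=C(c1cc(O[Si](C(C)C)(C(C)C)C(C)C)cc(O[Si](C(C)C)(C(C)C)C(C)C)c1)c1c(OCc2ccc(O[Si](C(C)C)(C(C)C)C(C)C)c(OC)c2)cc(cc1OCc1ccc(O[Si](C(C)C)(C(C)C)C(C)C)c(OC)c1)[C@@H]1c2c(OCc3ccc(O[Si](C(C)C)(C(C)C)C(C)C)cc3)cc(cc2O[C@H]1c1ccc(O[Si](C(C)C)(C(C)C)C(C)C)cc1)C(=O)N(CC)CC | intermediate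
28 | (2R,3S,2'R,3'R) isomer of 29 (unprimed ring cis) | COc1cc([C@@H]2Oc3cc([C@@H]4c5c(OCc6ccc(O[Si](C(C)C)(C(C)C)C(C)C)cc6)cc(C(=O)N(CC)CC)cc5O[C@H]4c4ccc(O[Si](C(C)C)(C(C)C)C(C)C)cc4)cc(OCc4ccc(O[Si](C(C)C)(C(C)C)C(C)C)c(OC)c4)c3[C@@H]2c2cc(O[Si](C(C)C)(C(C)C)C(C)C)cc(O[Si](C(C)C)(C(C)C)C(C)C)c2)ccc1O[Si](C(C)C)(C(C)C)C(C)C | intermediate
29 | (2S,3S,2'R,3'R)-bis(dihydrobenzofuran) C6' diethylamide, six TIPS ethers, 4-(TIPSO)benzyl on O–C4', 3-methoxy-4-(TIPSO)benzyl on O–C4 | COc1cc([C@H]2Oc3cc([C@@H]4c5c(OCc6ccc(O[Si](C(C)C)(C(C)C)C(C)C)cc6)cc(C(=O)N(CC)CC)cc5O[C@H]4c4ccc(O[Si](C(C)C)(C(C)C)C(C)C)cc4)cc(OCc4ccc(O[Si](C(C)C)(C(C)C)C(C)C)c(OC)c4)c3[C@@H]2c2cc(O[Si](C(C)C)(C(C)C)C(C)C)cc(O[Si](C(C)C)(C(C)C)C(C)C)c2)ccc1O[Si](C(C)C)(C(C)C)C(C)C | intermediate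
30 | C6' carbaldehyde corresponding to 29 | COc1cc([C@H]2Oc3cc([C@@H]4c5c(OCc6ccc(O[Si](C(C)C)(C(C)C)C(C)C)cc6)cc(C=O)cc5O[C@H]4c4ccc(O[Si](C(C)C)(C(C)C)C(C)C)cc4)cc(OCc4ccc(O[Si](C(C)C)(C(C)C)C(C)C)c(OC)c4)c3[C@@H]2c2cc(O[Si](C(C)C)(C(C)C)C(C)C)cc(O[Si](C(C)C)(C(C)C)C(C)C)c2)ccc1O[Si](C(C)C)(C(C)C)C(C)C | intermediate
31 | fully protected gnetin K (seven TIPS ethers, two spare benzyl ethers, E-stilbene) | COc1cc([C@H]2Oc3cc([C@@H]4c5c(OCc6ccc(O[Si](C(C)C)(C(C)C)C(C)C)cc6)cc(/C=C/c6ccc(O[Si](C(C)C)(C(C)C)C(C)C)cc6)cc5O[C@H]4c4ccc(O[Si](C(C)C)(C(C)C)C(C)C)cc4)cc(OCc4ccc(O[Si](C(C)C)(C(C)C)C(C)C)c(OC)c4)c3[C@@H]2c2cc(O[Si](C(C)C)(C(C)C)C(C)C)cc(O[Si](C(C)C)(C(C)C)C(C)C)c2)ccc1O[Si](C(C)C)(C(C)C)C(C)C | intermediate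
32 | heptaphenol: gnetin K with 4-hydroxybenzyl on O–C4' and 4-hydroxy-3-methoxybenzyl on O–C4 | COc1cc([C@H]2Oc3cc([C@@H]4c5c(OCc6ccc(O)cc6)cc(/C=C/c6ccc(O)cc6)cc5O[C@H]4c4ccc(O)cc4)cc(OCc4ccc(O)c(OC)c4)c3[C@@H]2c2cc(O)cc(O)c2)ccc1O | intermediate
33 | gnetin K (2S,3S,2'R,3'R; E) | COc1cc([C@H]2Oc3cc([C@@H]4c5c(O)cc(/C=C/c6ccc(O)cc6)cc5O[C@H]4c4ccc(O)cc4)cc(O)c3[C@@H]2c2cc(O)cc(O)c2)ccc1O | target

Total step count: 20.
Longest linear sequence: 12 steps (1 → 2 → 3 → 10 → 18 → 21 → 22 → 23 → 26 → 29 → 30 → 31 → 33). The branch 8 → 11 → 12 → 13 → 18 is equally long.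

The three steps most likely to fail

**Step 13.**
- Process: the primary 4-silyloxybenzyl ether on O–C4' may ionise before the cis-to-trans equilibration at C2' is complete. The liberated benzyl cation would then alkylate the electron-rich rings.
- Fallback: the acid is left out and cis adduct 20 is isolated. It is treated with CF3CO2H and thioanisole in CH2Cl2. The sulfide removes the primary benzyl group deliberately, by an SN2-type push–pull cleavage, as a sulfonium salt. Its addition to the hindered C2' cation is reversible, so C2' can equilibrate at leisure. This should give the trans C4' phenol (2R,3R)-3-[3,5-bis(allyloxy)-4-bromophenyl]-N,N-diethyl-4-hydroxy-2-[4-(triisopropylsilyloxy)phenyl]-2,3-dihydrobenzofuran-6-carboxamide F1. A Mitsunobu reaction of this phenol with alcohol 3 (PPh3, DIAD, THF) restores the ether and rejoins the route at 21.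

**Step 16.**
- Process: the doubly ortho-substituted aryllithium 24 may add only sluggishly to nitrile 15 on warming. That leaves time for proton transfer from C3'–H or an O–CH2Ar position, with loss of configuration or ring opening, or for attack on the diethylamide.
- Fallback: it sets out from 23. After the same exchange, 24 is intercepted at −78 °C by the far more electrophilic 3,5-bis(triisopropylsilyloxy)benzaldehyde F2, made from commercial 3,5-dihydroxybenzaldehyde with TIPSCl and imidazole. This gives the diarylcarbinol F3 as both carbinol epimers, which is of no consequence. Dess–Martin periodinane in CH2Cl2 oxidises it to the diaryl ketone F4. Prolonged heating with anhydrous hydrazine and AcOH in n-BuOH condenses the ketone to hydrazone 26, where the route is rejoined.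

**Step 20.**
- Process: the two quinone methides set free in basic medium may alkylate the polyphenol product faster than the thiol traps them. Long exposure to base also invites phenoxide-driven opening of the dihydrofuran rings.
- Fallback: the spare ethers are removed before the stilbene exists, so the last step becomes a plain desilylation. Aldehyde 30 is treated with CF3CO2H and thioanisole in CH2Cl2 to give the C4,C4'-dihydroxy aldehyde F5. Horner–Wadsworth–Emmons reaction with an excess of the anion of 4 (KN(SiMe3)2, THF; the two phenoxides are meta or remote to the formyl group) gives the pentasilylated stilbene diol F6. Bu4NF buffered with AcOH in THF then gives 33.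

Further compounds
F1 | step 13 | (2R,3R)-3-[3,5-bis(allyloxy)-4-bromophenyl]-N,N-diethyl-4-hydroxy-2-[4-(triisopropylsilyloxy)phenyl]-2,3-dihydrobenzofuran-6-carboxamide | C=CCOc1cc(cc(OCC=C)c1Br)[C@@H]1c2c(O)cc(cc2O[C@H]1c1ccc(O[Si](C(C)C)(C(C)C)C(C)C)cc1)C(=O)N(CC)CC
F2 | step 16 | 3,5-bis(triisopropylsilyloxy)benzaldehyde | O=Cc1cc(O[Si](C(C)C)(C(C)C)C(C)C)cc(O[Si](C(C)C)(C(C)C)C(C)C)c1
F3 | step 16 | diarylcarbinol: Br of 23 replaced by CH(OH)[3,5-bis(TIPSO)phenyl], carbinol centre unassigned | OC(c1cc(O[Si](C(C)C)(C(C)C)C(C)C)cc(O[Si](C(C)C)(C(C)C)C(C)C)c1)c1c(OCc2ccc(O[Si](C(C)C)(C(C)C)C(C)C)c(OC)c2)cc(cc1OCc1ccc(O[Si](C(C)C)(C(C)C)C(C)C)c(OC)c1)[C@@H]1c2c(OCc3ccc(O[Si](C(C)C)(C(C)C)C(C)C)cc3)cc(cc2O[C@H]1c1ccc(O[Si](C(C)C)(C(C)C)C(C)C)cc1)C(=O)N(CC)CC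
F4 | step 16 | diaryl ketone: Br of 23 replaced by C(=O)[3,5-bis(TIPSO)phenyl] | O=C(c1cc(O[Si](C(C)C)(C(C)C)C(C)C)cc(O[Si](C(C)C)(C(C)C)C(C)C)c1)c1c(OCc2ccc(O[Si](C(C)C)(C(C)C)C(C)C)c(OC)c2)cc(cc1OCc1ccc(O[Si](C(C)C)(C(C)C)C(C)C)c(OC)c1)[C@@H]1c2c(OCc3ccc(O[Si](C(C)C)(C(C)C)C(C)C)cc3)cc(cc2O[C@H]1c1ccc(O[Si](C(C)C)(C(C)C)C(C)C)cc1)C(=O)N(CC)CC
F5 | step 20 | C4,C4'-dihydroxy aldehyde: 30 without its two primary benzyl ethers | COc1cc([C@H]2Oc3cc([C@@H]4c5c(O)cc(C=O)cc5O[C@H]4c4ccc(O[Si](C(C)C)(C(C)C)C(C)C)cc4)cc(O)c3[C@@H]2c2cc(O[Si](C(C)C)(C(C)C)C(C)C)cc(O[Si](C(C)C)(C(C)C)C(C)C)c2)ccc1O[Si](C(C)C)(C(C)C)C(C)C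
F6 | step 20 | pentakis(TIPS) ether of gnetin K with free C4 and C4' hydroxyls | COc1cc([C@H]2Oc3cc([C@@H]4c5c(O)cc(/C=C/c6ccc(O[Si](C(C)C)(C(C)C)C(C)C)cc6)cc5O[C@H]4c4ccc(O[Si](C(C)C)(C(C)C)C(C)C)cc4)cc(O)c3[C@@H]2c2cc(O[Si](C(C)C)(C(C)C)C(C)C)cc(O[Si](C(C)C)(C(C)C)C(C)C)c2)ccc1O[Si](C(C)C)(C(C)C)C(C)C
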